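**Plan**

- Retrosynthetic cuts: the C3–O ester bond, then the C3 carbinol back to a C3 ketone, then O1–C2 of ring C, and in the open chain C2–C1' (to ring B) and C4–C4a (to ring A).
- Enabling feature: C2 carries O1, ring B and C3. With C3 as a ketone, C2 can be the carbene carbon of an α-aryl diazoketone, and the ring A phenol oxygen that becomes O1 sits five atoms away, placed for a six-membered closure.
- Forward: rings A and B are bought. O-allylation and Claisen rearrangement put C4–C3–C2 on ring A, the derived epoxide is opened at C2 by the ring B aryl Grignard reagent, and oxidation plus diazo transfer give the diazoketone.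
- Ring C is the only ring made; it closes in step 9 by carbene O–H insertion. Reduction, esterification and hydrogenolysis finish the route.
- Stereochemistry: C2 (R) comes from face-selective protonation under a chiral phosphoric acid during the insertion. C3 (R) comes from hydride attack anti to ring B on the (2R) ketone, giving the 2,3-cis alcohol.

Key step: step 9

Assumption: 3,5-bis(benzyloxy)phenol, 1,2-bis(benzyloxy)-4-bromobenzene and 3-hydroxy-4,5-dimethoxybenzoic acid are taken as purchasable.
Assumption: the sense of induction of the chiral phosphoric acid cannot be predicted with certainty for this substrate; the enantiomer of the acid that leads to the (2R) ketone is assigned by a trial run.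

**Route**

Step 1
Reactants: 1 3,5-bis(benzyloxy)phenol; 2 allyl bromide
Product: 3 1-(allyloxy)-3,5-bis(benzyloxy)benzene
Conditions: K2CO3, acetone, reflux
Reagents that add atoms: none
Why: Williamson ether synthesis on the only free phenol; carbonate in acetone favours O- over C-allylation.

Step 2
Reactants: 3 1-(allyloxy)-3,5-bis(benzyloxy)benzene
Product: 4 2-allyl-3,5-bis(benzyloxy)phenol
Conditions: N,N-diethylaniline, 195 °C, argon
Reagents that add atoms: none
Why: Aromatic Claisen rearrangement ([3,3]-sigmatropic shift, then tautomerisation); the two ortho positions are equivalent by symmetry, so one C-allyl phenol should form, and the allyl group supplies C4, C3 and C2 of ring C.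

Step 3
Reactants: 4 2-allyl-3,5-bis(benzyloxy)phenol
Product: 5 [2-allyl-3,5-bis(benzyloxy)phenoxy]triisopropylsilane
Conditions: i-Pr3SiCl, imidazole, DMF, rt
Reagents that add atoms: chlorotriisopropylsilane, CC(C)[Si](Cl)(C(C)C)C(C)C
Why: Silylation of the phenol; the bulky silyl ether prevents the ortho oxygen from closing onto the epoxide or the ketone (dihydrobenzofuran or benzofuran formation) in the next steps and should resist the Grignard reagent, DBU and O-to-O migration.

Step 4
Reactants: 5 [2-allyl-3,5-bis(benzyloxy)phenoxy]triisopropylsilane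
Product: 6 rac-{3,5-bis(benzyloxy)-2-[(oxiran-2-yl)methyl]phenoxy}triisopropylsilane
Conditions: mCPBA, CH2Cl2/0.5 M aq. NaHCO3 (two-phase), 0 °C → rt
Reagents that add atoms: 3-chloroperoxybenzoic acid, O=C(OO)c1cccc(Cl)c1
Why: Prilezhaev epoxidation of the terminal alkene under buffered conditions that keep the epoxide closed; the racemic stereocentre formed here is erased at step 6.

Step 5
Reactants: 6 rac-{3,5-bis(benzyloxy)-2-[(oxiran-2-yl)methyl]phenoxy}triisopropylsilane; 7 1,2-bis(benzyloxy)-4-bromobenzene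
Product: 9 rac-1-[3,4-bis(benzyloxy)phenyl]-3-[2,4-bis(benzyloxy)-6-(triisopropylsilyloxy)phenyl]propan-2-ol, via [3,4-bis(benzyloxy)phenyl]magnesium bromide 8 (not isolated)
Conditions: 7, Mg, THF, reflux; then CuBr·SMe2 (10 mol %), 6, THF, −30 → 0 °C; aq. NH4Cl
Reagents that add atoms: none
Why: Copper-catalysed SN2 opening of a terminal epoxide by an aryl Grignard reagent at the unsubstituted carbon, which forms the C2–C1' bond to ring B.

Step 6
Reactants: 9 rac-1-[3,4-bis(benzyloxy)phenyl]-3-[2,4-bis(benzyloxy)-6-(triisopropylsilyloxy)phenyl]propan-2-ol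
Product: 10 1-[3,4-bis(benzyloxy)phenyl]-3-[2,4-bis(benzyloxy)-6-(triisopropylsilyloxy)phenyl]propan-2-one
Conditions: Dess–Martin periodinane, pyridine, CH2Cl2, 0 °C → rt
Reagents that add atoms: none
Why: Dess–Martin oxidation of the secondary alcohol under near-neutral conditions that leave the silyl ether, the benzyl ethers and both electron-rich rings untouched.

Step 7
Reactants: 10 1-[3,4-bis(benzyloxy)phenyl]-3-[2,4-bis(benzyloxy)-6-(triisopropylsilyloxy)phenyl]propan-2-one
Product: 11 1-diazo-1-[3,4-bis(benzyloxy)phenyl]-3-[2,4-bis(benzyloxy)-6-(triisopropylsilyloxy)phenyl]propan-2-one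
Conditions: 4-acetamidobenzenesulfonyl azide (1.1 equiv), DBU, MeCN, 0 °C → rt
Reagents that add atoms: 4-acetamidobenzenesulfonyl azide, CC(=O)Nc1ccc(cc1)S(=O)(=O)N=[N+]=[N-]
Why: Regitz diazo transfer to a benzyl ketone; the ring B methylene should react because it is the more acidic and less hindered one, the enolate on the ring A side having to conjugate with a twisted, electron-rich 2,6-dioxygenated ring.

Step 8
Reactants: 11 1-diazo-1-[3,4-bis(benzyloxy)phenyl]-3-[2,4-bis(benzyloxy)-6-(triisopropylsilyloxy)phenyl]propan-2-one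
Product: 12 1-diazo-1-[3,4-bis(benzyloxy)phenyl]-3-[2,4-bis(benzyloxy)-6-hydroxyphenyl]propan-2-one
Conditions: Bu4NF, AcOH (1 equiv each), THF, 0 °C
Reagents that add atoms: none
Why: Fluoride cleavage of the aryl silyl ether; acetic acid buffering avoids free phenoxide, and the acceptor-stabilised diazoketone should tolerate these conditions.

Step 9
Reactants: 12 1-diazo-1-[3,4-bis(benzyloxy)phenyl]-3-[2,4-bis(benzyloxy)-6-hydroxyphenyl]propan-2-one
Product: 13 (2R)-5,7-bis(benzyloxy)-2-[3,4-bis(benzyloxy)phenyl]chroman-3-one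
Conditions: Rh2(O2CCPh3)4 (1 mol %), 6,6'-bis(2,4,6-triisopropylphenyl)-1,1'-spirobiindane-7,7'-diyl hydrogen phosphate (5 mol %, enantiomer giving the 2R configuration), 4 Å MS, CHCl3, 0 °C, slow addition of 12 (final 0.01 M); cold filtration through a short silica pad, used at once
Reagents that add atoms: none
Why: Proposed new method: Rh2(O2CCPh3)4 expels N2 from 12 to give a donor/acceptor rhodium carbene at C2, the ring A phenol oxygen adds to it to form an oxonium ylide that collapses to the C2=C3 enol, and the chiral phosphoric acid relays the proton from oxygen to one face of C2, which completes the O1–C2 bond and sets (2R). The closest known reactions are the dirhodium carboxylate/chiral phosphoric acid co-catalysed enantioselective heteroatom–H insertions of α-aryl-α-diazoketones and the copper-catalysed enantioselective intramolecular phenolic O–H insertion of diazoesters to 2-substituted chromans; their combination on an aryl diazoketone closing a chroman-3-one has not been shown. Ring C closes in a six-membered exo mode, the oxygen attacking the carbene carbon five atoms away with the Rh=C bond outside the new ring. The C2 stereocentre is controlled by the catalyst alone, through face-selective proton delivery inside the hydrogen-bonded enol–phosphate pair, since 12 has no stereocentre. The step needs chemoselectivity for the phenol O–H over the C5 benzyloxy oxygen (ylide formation and 1,2-benzyl shift), over Wolff rearrangement and over intermolecular insertion; the fast proton transfer from the phenol-derived ylide, the donor aryl group on the carbene, the lack of hydrogen on the atoms next to the carbene carbon and slow addition at high dilution should secure it. Because C2–H of 13 is acidic, the ketone is not stored but reduced immediately.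

Step 10
Reactants: 13 (2R)-5,7-bis(benzyloxy)-2-[3,4-bis(benzyloxy)phenyl]chroman-3-one
Product: 14 (2R,3R)-5,7-bis(benzyloxy)-2-[3,4-bis(benzyloxy)phenyl]chroman-3-ol
Conditions: LiBH(s-Bu)3, LiBr, THF, −78 °C; aq. NH4Cl
Reagents that add atoms: none
Why: Diastereoselective ketone reduction by a bulky trialkylborohydride, which attacks C3 from the face of ring C opposite to ring B and so sets C3 as R (2,3-cis); the fast, cold reduction leaves no time for enolisation at C2.

Step 11
Reactants: 15 3-hydroxy-4,5-dimethoxybenzoic acid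
Product: 17 3-(benzyloxy)-4,5-dimethoxybenzoic acid, via benzyl 3-(benzyloxy)-4,5-dimethoxybenzoate 16 (not isolated)
Conditions: BnBr (2.2 equiv), K2CO3, DMF, 60 °C; then NaOH, MeOH/H2O, 70 °C; aq. HCl
Reagents that add atoms: benzyl bromide, BrCc1ccccc1
Why: Williamson benzylation of phenol and carboxylate, then saponification of the benzyl ester in the same pot, leaves only the phenol masked as its benzyl ether.

Step 12
Reactants: 14 (2R,3R)-5,7-bis(benzyloxy)-2-[3,4-bis(benzyloxy)phenyl]chroman-3-ol; 17 3-(benzyloxy)-4,5-dimethoxybenzoic acid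
Product: 18 (2R,3R)-5,7-bis(benzyloxy)-2-[3,4-bis(benzyloxy)phenyl]chroman-3-yl 3-(benzyloxy)-4,5-dimethoxybenzoate
Conditions: DCC, DMAP, CH2Cl2, rt
Reagents that add atoms: none
Why: Steglich esterification; the acylpyridinium intermediate acylates the axial C3 hydroxyl without breaking the C3–O bond, so C2 and C3 keep their configuration.

Step 13
Reactants: 18 (2R,3R)-5,7-bis(benzyloxy)-2-[3,4-bis(benzyloxy)phenyl]chroman-3-yl 3-(benzyloxy)-4,5-dimethoxybenzoate
Product: 19 (2R,3R)-2-(3,4-dihydroxyphenyl)-5,7-dihydroxychroman-3-yl 3-hydroxy-4,5-dimethoxybenzoate (CNP0331021.1)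
Conditions: H2 (1 atm), Pd(OH)2/C, THF/MeOH, rt
Reagents that add atoms: none
Why: Hydrogenolysis of the five O-benzyl ethers under neutral conditions, which should leave the benzoate ester and the C2 and C3 stereocentres untouched.

**Compound list**

1 | 3,5-bis(benzyloxy)phenol | Oc1cc(OCc2ccccc2)cc(OCc2ccccc2)c1 | starting material
2 | allyl bromide (3-bromoprop-1-ene) | C=CCBr | starting material
3 | 1-(allyloxy)-3,5-bis(benzyloxy)benzene | C=CCOc1cc(OCc2ccccc2)cc(OCc2ccccc2)c1 | intermediate
4 | 2-allyl-3,5-bis(benzyloxy)phenol | C=CCc1c(O)cc(OCc2ccccc2)cc1OCc1ccccc1 | intermediate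
5 | [2-allyl-3,5-bis(benzyloxy)phenoxy]triisopropylsilane | C=CCc1c(O[Si](C(C)C)(C(C)C)C(C)C)cc(OCc2ccccc2)cc1OCc1ccccc1 | intermediate
6 | rac-{3,5-bis(benzyloxy)-2-[(oxiran-2-yl)methyl]phenoxy}triisopropylsilane | C1OC1Cc1c(O[Si](C(C)C)(C(C)C)C(C)C)cc(OCc2ccccc2)cc1OCc1ccccc1 | intermediate
7 | 1,2-bis(benzyloxy)-4-bromobenzene | Brc1ccc(OCc2ccccc2)c(OCc2ccccc2)c1 | starting material
8 | [3,4-bis(benzyloxy)phenyl]magnesium bromide (not isolated) | Br[Mg]c1ccc(OCc2ccccc2)c(OCc2ccccc2)c1 | intermediate
9 | rac-1-[3,4-bis(benzyloxy)phenyl]-3-[2,4-bis(benzyloxy)-6-(triisopropylsilyloxy)phenyl]propan-2-ol | OC(Cc1ccc(OCc2ccccc2)c(OCc2ccccc2)c1)Cc1c(O[Si](C(C)C)(C(C)C)C(C)C)cc(OCc2ccccc2)cc1OCc1ccccc1 | intermediate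
10 | 1-[3,4-bis(benzyloxy)phenyl]-3-[2,4-bis(benzyloxy)-6-(triisopropylsilyloxy)phenyl]propan-2-one | O=C(Cc1ccc(OCc2ccccc2)c(OCc2ccccc2)c1)Cc1c(O[Si](C(C)C)(C(C)C)C(C)C)cc(OCc2ccccc2)cc1OCc1ccccc1 | intermediate
11 | 1-diazo-1-[3,4-bis(benzyloxy)phenyl]-3-[2,4-bis(benzyloxy)-6-(triisopropylsilyloxy)phenyl]propan-2-one | [N-]=[N+]=C(c1ccc(OCc2ccccc2)c(OCc2ccccc2)c1)C(=O)Cc1c(O[Si](C(C)C)(C(C)C)C(C)C)cc(OCc2ccccc2)cc1OCc1ccccc1 | intermediate
12 | 1-diazo-1-[3,4-bis(benzyloxy)phenyl]-3-[2,4-bis(benzyloxy)-6-hydroxyphenyl]propan-2-one | [N-]=[N+]=C(c1ccc(OCc2ccccc2)c(OCc2ccccc2)c1)C(=O)Cc1c(O)cc(OCc2ccccc2)cc1OCc1ccccc1 | intermediate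
13 | (2R)-5,7-bis(benzyloxy)-2-[3,4-bis(benzyloxy)phenyl]chroman-3-one | O=C1Cc2c(OCc3ccccc3)cc(OCc3ccccc3)cc2O[C@@H]1c1ccc(OCc2ccccc2)c(OCc2ccccc2)c1 | intermediate
14 | (2R,3R)-5,7-bis(benzyloxy)-2-[3,4-bis(benzyloxy)phenyl]chroman-3-ol | O[C@@H]1Cc2c(OCc3ccccc3)cc(OCc3ccccc3)cc2O[C@@H]1c1ccc(OCc2ccccc2)c(OCc2ccccc2)c1 | intermediate
15 | 3-hydroxy-4,5-dimethoxybenzoic acid | COc1cc(C(=O)O)cc(O)c1OC | starting material
16 | benzyl 3-(benzyloxy)-4,5-dimethoxybenzoate (not isolated) | COc1cc(C(=O)OCc2ccccc2)cc(OCc2ccccc2)c1OC | intermediate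
17 | 3-(benzyloxy)-4,5-dimethoxybenzoic acid | COc1cc(C(=O)O)cc(OCc2ccccc2)c1OC | intermediate
18 | (2R,3R)-5,7-bis(benzyloxy)-2-[3,4-bis(benzyloxy)phenyl]chroman-3-yl 3-(benzyloxy)-4,5-dimethoxybenzoate | COc1cc(C(=O)O[C@@H]2Cc3c(OCc4ccccc4)cc(OCc4ccccc4)cc3O[C@@H]2c2ccc(OCc3ccccc3)c(OCc3ccccc3)c2)cc(OCc2ccccc2)c1OC | intermediate
19 | (2R,3R)-2-(3,4-dihydroxyphenyl)-5,7-dihydroxychroman-3-yl 3-hydroxy-4,5-dimethoxybenzoate | COc1cc(C(=O)O[C@@H]2Cc3c(O)cc(O)cc3O[C@@H]2c2ccc(O)c(O)c2)cc(O)c1OC | target

**Step count**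

Total: 13 steps. Longest linear sequence: 12 steps (steps 1–10, 12 and 13, from 1 to 19); step 11 is a one-step side branch.

**Steps most likely to fail**

1. Step 9 (bears the label "Proposed new method:"). The proton transfer to C2 may show poor facial selectivity, the acid co-catalyst may re-enolise the product and erode the C2 configuration, or the carbene may be diverted into ylide formation at the C5 benzyl ether. The fallback uses known chemistry and sets out from 12. Ring C is closed without chiral control by Rh2(OAc)4 in CH2Cl2, the long-established intramolecular O–H insertion of diazoketones, to give rac-5,7-bis(benzyloxy)-2-[3,4-bis(benzyloxy)phenyl]chroman-3-one F1. The lability of C2 is then used: hydrogenation under dynamic kinetic resolution with a Noyori-type catalyst, RuCl2[(S)-xylbinap][(S)-daipen] or its antipode (whichever gives the 2R,3R isomer), with catalytic t-BuOK in i-PrOH under H2. This reaction class is known to turn racemic α-aryl and α-aryloxy cycloalkanones into single cis alcohols, and it should reduce one enantiomer of the equilibrating ketone. The fallback comes back to the route at 14.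

2. Step 7. Diazo transfer may show incomplete site selectivity between the two benzylic methylenes, or a second transfer may occur. The fallback sets out from 5 and fixes the diazo position by forming the C2–aryl bond last.
   - Lemieux–Johnson cleavage of 5 (K2OsO4·2H2O cat., NaIO4, 2,6-lutidine, dioxane/H2O) should give 2-[2,4-bis(benzyloxy)-6-(triisopropylsilyloxy)phenyl]acetaldehyde F2.
   - Pinnick oxidation (NaClO2, NaH2PO4, 2-methylbut-2-ene, t-BuOH/H2O) gives 2-[2,4-bis(benzyloxy)-6-(triisopropylsilyloxy)phenyl]acetic acid F3.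
   - Isobutyl chloroformate and N-methylmorpholine in THF at −15 °C convert it into 2-[2,4-bis(benzyloxy)-6-(triisopropylsilyloxy)phenyl]acetic isobutyl carbonic anhydride F4, which ethereal CH2N2 turns into 1-diazo-3-[2,4-bis(benzyloxy)-6-(triisopropylsilyloxy)phenyl]propan-2-one F5.
   - In parallel, copper-catalysed halogen exchange on 7 (NaI, CuI cat., N,N'-dimethylethylenediamine, dioxane, 110 °C) gives 1,2-bis(benzyloxy)-4-iodobenzene F6.
   - The known palladium-catalysed C–H arylation of acyldiazomethanes with aryl iodides (Pd(PPh3)4, Ag2CO3, Et3N, toluene, rt) then joins F5 and F6 with the diazo group retained. The fallback comes back to the route at 11.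

3. Step 4. The peracid may oxidise the electron-rich ring A in competition with the slow epoxidation of a monosubstituted alkene. The fallback sets out from 5 and builds the epoxide without a peracid.
   - Upjohn dihydroxylation (K2OsO4·2H2O cat., N-methylmorpholine N-oxide, acetone/H2O), which is selective for the alkene, should give rac-3-[2,4-bis(benzyloxy)-6-(triisopropylsilyloxy)phenyl]propane-1,2-diol F7.
   - Tin-catalysed sulfonylation of the primary hydroxyl (TsCl, Bu2SnO cat., Et3N, CH2Cl2) gives rac-3-[2,4-bis(benzyloxy)-6-(triisopropylsilyloxy)phenyl]-2-hydroxypropyl 4-methylbenzenesulfonate F8.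
   - NaH in THF at 0 °C closes the oxirane by intramolecular Williamson displacement. The fallback comes back to the route at 6.

**Further compounds**

F1 | step 9 | rac-5,7-bis(benzyloxy)-2-[3,4-bis(benzyloxy)phenyl]chroman-3-one | O=C1Cc2c(OCc3ccccc3)cc(OCc3ccccc3)cc2OC1c1ccc(OCc2ccccc2)c(OCc2ccccc2)c1
F2 | step 7 | 2-[2,4-bis(benzyloxy)-6-(triisopropylsilyloxy)phenyl]acetaldehyde | O=CCc1c(O[Si](C(C)C)(C(C)C)C(C)C)cc(OCc2ccccc2)cc1OCc1ccccc1
F3 | step 7 | 2-[2,4-bis(benzyloxy)-6-(triisopropylsilyloxy)phenyl]acetic acid | OC(=O)Cc1c(O[Si](C(C)C)(C(C)C)C(C)C)cc(OCc2ccccc2)cc1OCc1ccccc1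
F4 | step 7 | 2-[2,4-bis(benzyloxy)-6-(triisopropylsilyloxy)phenyl]acetic isobutyl carbonic anhydride | CC(C)COC(=O)OC(=O)Cc1c(O[Si](C(C)C)(C(C)C)C(C)C)cc(OCc2ccccc2)cc1OCc1ccccc1
F5 | step 7 | 1-diazo-3-[2,4-bis(benzyloxy)-6-(triisopropylsilyloxy)phenyl]propan-2-one | [N-]=[N+]=CC(=O)Cc1c(O[Si](C(C)C)(C(C)C)C(C)C)cc(OCc2ccccc2)cc1OCc1ccccc1
F6 | step 7 | 1,2-bis(benzyloxy)-4-iodobenzene | Ic1ccc(OCc2ccccc2)c(OCc2ccccc2)c1
F7 | step 4 | rac-3-[2,4-bis(benzyloxy)-6-(triisopropylsilyloxy)phenyl]propane-1,2-diol | OCC(O)Cc1c(O[Si](C(C)C)(C(C)C)C(C)C)cc(OCc2ccccc2)cc1OCc1ccccc1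
F8 | step 4 | rac-3-[2,4-bis(benzyloxy)-6-(triisopropylsilyloxy)phenyl]-2-hydroxypropyl 4-methylbenzenesulfonate | Cc1ccc(cc1)S(=O)(=O)OCC(O)Cc1c(O[Si](C(C)C)(C(C)C)C(C)C)cc(OCc2ccccc2)cc1OCc1ccccc1
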